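**Retrosynthetic overview**
1. The C2–C3–C4 chain, with its isopropyl and isobutyl groups, is the self-aldol dimer of isovaleraldehyde (an α-branched enal). Rings A and C are formylated phloroglucinols.
2. The disconnections are C2–C1' (Knoevenagel), C4–C4a (vinylogous 1,6-Friedel–Crafts), C3–H (tautomerisation) and C2–O1 (oxa-Michael). The quinone methide + styrene [4+2] is not used.
3. Ring order: aromatic rings A and C come ready-made. In one flask a sacrificial 2H-pyran (ring B') closes on ring C by oxa-6π and reopens, and then the final pyran ring B closes on ring A.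
4. Stereochemistry: C4 is set by a chiral phosphoric acid. C3 and C2 are relayed from C4 by allylic strain and a chair-like, reversible closure.
5. Feed steps: twofold Vilsmeier formylation of phloroglucinol, and aldol condensation of isovaleraldehyde.

Notation: the chroman numbering of the target (O1, C2, C3, C4, C4a to C8a) is used for these atoms in all intermediates. Ring A is the benzo ring, ring B the pyran ring and ring C the 2-aryl ring.
Assumption: one enantiomer of the phosphoric acid is taken to give the 4S adduct; a calibration run settles the choice.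

**Step 1**
Reactants: 1 phloroglucinol (benzene-1,3,5-triol)
Product: 3 2,4,6-trihydroxybenzene-1,3-dicarbaldehyde, via bis(iminium) salt 2 (not isolated)
Conditions: POCl3 (2.4 equiv), DMF (2.4 equiv), 1,4-dioxane, 0 °C to rt, 12 h; then ice-water, filter
Reagents that add atoms: N,N-dimethylformamide CN(C)C=O; water O
Why: Twofold Vilsmeier–Haack formylation of the very electron-rich arene stops at the bis(iminium) stage because two cationic groups deactivate the last free position, and hydrolysis gives the dialdehyde; no stereocentre is formed.

**Step 2**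
Reactants: 4 isovaleraldehyde (3-methylbutanal), two molecules
Product: 6 (E)-2-isopropyl-5-methylhex-2-enal, via aldol adduct 5 (not isolated)
Conditions: NaOH (10 mol %), H2O/MeOH, reflux, 3 h; distil
Reagents that add atoms: none
Why: Base-catalysed self-aldol addition followed by E1cB dehydration (aldol condensation) gives the more stable E-enal; no stereocentre survives and the alkene geometry is erased in step 3.

**Step 3**
Reactants: 3 2,4,6-trihydroxybenzene-1,3-dicarbaldehyde; 6 (E)-2-isopropyl-5-methylhex-2-enal; 7 2,4,6-trihydroxybenzaldehyde
Product: 12 5-[(2R,3R,4S)-6-formyl-5,7-dihydroxy-4-isobutyl-3-isopropylchroman-2-yl]-2,4,6-trihydroxybenzene-1,3-dicarbaldehyde, via dienone 8 (not isolated), via chromene 9 (not isolated), via styrene 10 (not isolated), via quinone methide 11 (not isolated)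
Conditions: 3 (1.05 equiv), 6 (1.0 equiv), MeNHCH2CH2NHMe (5 mol %), 3,3'-bis(2,4,6-triisopropylphenyl)-1,1'-binaphthyl-2,2'-diyl hydrogen phosphate (20 mol %, of the handedness that gives the 4S adduct), 4 Å molecular sieves, ClCH2CH2Cl, 60 °C, 12 h; then 7 (1.5 equiv, in EtOAc), 50 °C, 48 h
Reagents that add atoms: none
Why: Proposed new method: the diammonium phosphate salt drives a Knoevenagel condensation of 3 at the carbonyl carbon of 6 to dienone 8, which rests as 2H-chromene 9 after oxa-6π electrocyclisation (the known formal [3+3] chromene synthesis, first pyran ring); thermal reopening returns s-cis 8, which the free chiral phosphoric acid binds by hydrogen bonds together with phenol 7, so that the free ring carbon of 7 attacks the less hindered terminus C4 rather than the doubly flanked C2 and sets C4 as S under catalyst control (a vinylogous 1,6-Friedel–Crafts addition whose closest known types are phosphoric-acid-catalysed additions of phenols to ortho-quinone methides made in situ and remote additions to extended quinone methides); allylic 1,3-strain with ring C in (Z)-10 then holds C4–H in the alkene plane, so C3 is protonated anti to ring A to give the 3,4-cis relation (the known o-hydroxystyrene/quinone methide tautomerisation); and the OH of ring A para to its formyl group closes ring B on 11 by a reversible, chair-like oxa-Michael addition with ring C and isopropyl equatorial and isobutyl pseudoaxial, away from 5-OH, to give the 2,3-trans relation (second pyran ring).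

**Compound list**
1 | phloroglucinol | Oc1cc(O)cc(O)c1 | starting material
2 | bis(dimethyliminiomethyl)phloroglucinol bis(dichlorophosphate) | C[N+](C)=Cc1c(O)cc(O)c(C=[N+](C)C)c1O.[O-]P(=O)(Cl)Cl.[O-]P(=O)(Cl)Cl | intermediate
3 | 2,4,6-trihydroxybenzene-1,3-dicarbaldehyde (2,4-diformylphloroglucinol) | O=Cc1c(O)cc(O)c(C=O)c1O | intermediate
4 | isovaleraldehyde | CC(C)CC=O | starting material
5 | 3-hydroxy-2-isopropyl-5-methylhexanal (diastereomer mixture) | CC(C)CC(O)C(C=O)C(C)C | intermediate
6 | (E)-2-isopropyl-5-methylhex-2-enal | CC(C)C/C=C(/C=O)C(C)C | intermediate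
7 | 2,4,6-trihydroxybenzaldehyde | O=Cc1c(O)cc(O)cc1O | starting material
8 | 2,4-dihydroxy-5-(2-isopropyl-5-methylhex-2-enylidene)-6-oxocyclohexa-1,3-diene-1,3-dicarbaldehyde (vinylogous ortho-quinone methide, geometry mobile) | CC(C)CC=C(C(C)C)C=C1C(=O)C(C=O)=C(O)C(C=O)=C1O | intermediate
9 | 5,7-dihydroxy-2-isobutyl-3-isopropyl-2H-chromene-6,8-dicarbaldehyde (racemic, ring B') | CC(C)CC1Oc2c(C=O)c(O)c(C=O)c(O)c2C=C1C(C)C | intermediate
10 | 5-[(1Z,3S)-3-(3-formyl-2,4,6-trihydroxyphenyl)-2-isopropyl-5-methylhex-1-enyl]-2,4,6-trihydroxybenzene-1,3-dicarbaldehyde | CC(C)C[C@@H](/C(C(C)C)=C\c1c(O)c(C=O)c(O)c(C=O)c1O)c1c(O)cc(O)c(C=O)c1O | intermediate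
11 | ring C ortho-quinone methide tautomer of 10 (C1'=C2; C3–H and C4–H placed as in 12) | CC(C)C[C@@H]([C@@H](C(C)C)C=C1C(=O)C(C=O)=C(O)C(C=O)=C1O)c1c(O)cc(O)c(C=O)c1O | intermediate
12 | 5-[(2R,3R,4S)-6-formyl-5,7-dihydroxy-4-isobutyl-3-isopropylchroman-2-yl]-2,4,6-trihydroxybenzene-1,3-dicarbaldehyde (2,3-trans, 3,4-cis) | CC(C)C[C@@H]1c2c(cc(O)c(C=O)c2O)O[C@@H](c2c(O)c(C=O)c(O)c(C=O)c2O)[C@@H]1C(C)C | target

**Total step count:** 3. **Longest linear sequence:** 2 (1 → 3 → 12, or 4 → 6 → 12).

**Steps most likely to fail**

1. **Step 3.**
   - Risks: attack of 7 at C2 instead of C4; weak remote enantiocontrol at C4; an incomplete C3/C2 relay; and closure through the OH ortho to the formyl group, which would give the 8-formyl isomer.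
   - Fallback: it sets out from 4 and 7 and comes back at 11. Ring B is made first and ring C is attached last.
   - First stage: 7, two equivalents of 4 and (R)-2-[diphenyl(trimethylsilyloxy)methyl]pyrrolidine (20 mol %, PhCO2H, CHCl3, 0 °C) react by Mannich condensation and loss of the amine. This gives 2,6-dihydroxy-3-(3-methylbutylidene)-4-oxocyclohexa-1,5-diene-1-carbaldehyde F1.
   - Second stage: the catalyst enamine of the second 4 attacks F1 (the known aminocatalytic formal [4+2] of ortho-quinone methides with aldehydes). The product is (3S,4S)-2,5,7-trihydroxy-4-isobutyl-3-isopropylchroman-6-carbaldehyde F2. C4 is now set right at the reacting centre, and the minor diastereomer is removed by chromatography.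
   - Return: F2 reacts through its open hydroxy-aldehyde form with 3 under MeNHCH2CH2NHMe/AcOH. This erases C3 through the enamine, keeps C4 and gives 11 in equilibrium with 10, which closes to 12 as in the main route.

2. **Step 1.**
   - Risks: mixtures of mono-, di- and triformylated material, and poor solubility.
   - Fallback: it sets out from 7 and comes back at 3. One formyl group is bought with 7, and only one is added by a Duff reaction (hexamethylenetetramine 1.1 equiv, CF3CO2H, 90 °C, then 3 M HCl).
   - Basis: this is an aminomethylation/redox mechanism that is known to formylate phloroglucinol rings already carrying formyl groups. The detour makes no compound outside the list (F0).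

3. **Step 2.**
   - Risks: polycondensation, Tishchenko-type trimers and incomplete dehydration.
   - Fallback: it sets out from 4 and comes back at 6, by a directed aldol through a metalloenamine.
   - Sequence: 4 and cyclohexylamine give N-cyclohexyl-3-methylbutan-1-imine F3. Lithium diisopropylamide (THF, −78 °C) followed by one equivalent of 4 gives 1-(cyclohexylimino)-2-isopropyl-5-methylhexan-3-ol F4. Warm aqueous oxalic acid hydrolyses and dehydrates F4 to 6.

**Further compounds**
F1 | step 3 | 2,6-dihydroxy-3-(3-methylbutylidene)-4-oxocyclohexa-1,5-diene-1-carbaldehyde | CC(C)CC=C1C(=O)C=C(O)C(C=O)=C1O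
F2 | step 3 | (3S,4S)-2,5,7-trihydroxy-4-isobutyl-3-isopropylchroman-6-carbaldehyde (anomer mixture) | CC(C)C[C@@H]1c2c(cc(O)c(C=O)c2O)OC(O)[C@H]1C(C)C
F0 | step 1 | none | none
F3 | step 2 | N-cyclohexyl-3-methylbutan-1-imine | CC(C)CC=NC1CCCCC1
F4 | step 2 | 1-(cyclohexylimino)-2-isopropyl-5-methylhexan-3-ol | CC(C)CC(O)C(C=NC1CCCCC1)C(C)C
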